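## Analysis of the target

The target 33 is a bicyclic labdane: a trans-fused decalin (ring A: C1–C5 and C10; ring B: C5–C10) that carries on C9 a 3-methylidenepent-4-enyl chain (C11–C16), that is, a 2-substituted buta-1,3-diene. There are six stereocentres (C3, C4, C5, C8, C9, C10); C4 and C10 are quaternary and C8 is a tertiary carbinol. With the C10 methyl (C20) as reference: H-5 is anti (trans fusion); the C4 methyl and the equatorial C3 acetoxy group are syn; the hydroxymethyl carbon on C4 (called C19 here) is anti and equatorial. The C9 chain is axial and anti to C20 (the C9 epimer of the common labdanes), the C8 hydroxyl is equatorial and cis to that chain, and the C8 methyl is axial and syn to C20. Sensitive groups are the terminal conjugated diene (acid, radicals, oxidants, dienophiles), the tertiary alcohol (ionisation, and closure of an 8,12-ether whenever C12 is activated) and a secondary acetate 1,3 to a free primary alcohol (acyl migration under base). The difficulty lies in the congested C8–C9–C10 array with an axial chain between two fully substituted carbons, in the two quaternary centres, and in acetylating the more hindered secondary hydroxyl while the primary one stays free. The strategy rests on ring A: C3–O and C19–O are 1,3 across the quaternary C4, and C5, which carries C6, is β to C3. This is the pattern left by conjugate addition at C5 of a C3 enone followed by aldol capture of the enolate at C4, with the C10 quaternary centre already in place to direct both events.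

## Retrosynthetic reasoning

The last operations are protecting-group moves. The acetate must sit on the hindered secondary O-3 while the primary O-19 is free, so O-19 has to be masked when C3 is acylated and unmasked afterwards without base. This leads from 33 through 32 and 31 back to the fully silylated diene 30.

The C12–C13 bond is cut next. The diene is brought in intact as the 2-butadienyl Grignard reagent 29 (from chloroprene 28) and joined to the primary iodide 27. This puts the most fragile group into the molecule late and uses an unhindered sp3 centre as electrophile.

Iodide 27 is taken back through alcohol 26 and triol 24 to the γ-lactone 23. The lactone stores C12 at the acid level and O-8 in masked form. O-8 must be silylated before C12 is activated, since the free 8-hydroxyl would close a tetrahydrofuran.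

The C8–O bond of 23 is cut to the γ,δ-unsaturated acid 22. In the forward direction the carboxyl group on the C9 arm can reach C8 only on its own face, so the tether fixes the C8 configuration (O-8 cis to C11, methyl axial), which no external reagent would be likely to deliver.

The C9–C11 bond of 22 is cut by a [3,3] retron to the allylic alcohol 19. A suprafacial shift from an axial C7 oxygen places C11 axially on C9, anti to C20, which is the unusual C9 configuration of the target. The C7 oxygen of 19 is in turn removed to give alkene 18; the forward step is an allylic oxidation that delivers oxygen to the axial position.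

Ring B is opened at C8=C9 to the keto aldehyde 17. The two carbonyl carbons are 1,6 to each other, so an aldol reaction cannot close a six-membered ring here (it would give a five-membered one); a reductive carbonyl–carbonyl coupling is the reaction that joins C8 to C9 directly. This choice follows from the C5 donor: it must bring exactly C6, C7, C8 and C17. A 3-oxopentyl donor would carry one carbon too many. A 2-oxobutyl donor, which would allow an aldol closure to a C7 enone, would have to be a neopentyl-type β,β-dialkoxy organomagnesium reagent, prone to β-elimination and slow to transfer from copper. The γ-ketal 3-oxobutyl reagent 11 is the reliable one.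

Keto aldehyde 17 goes back through silyl ether 16 and diol 15 to the ring-A hydroxy ketone 14. C3 is reduced before ring B is made, so that no second ketone competes in the carbonyl coupling, and the primary O-19 is silylated selectively at the diol stage.

The key disconnection cuts C5–C6 and C4–C19 of 14 and gives three components: enone 7, Grignard reagent 11 and formaldehyde 12. Two C–C bonds, the quaternary C4 and the C5 stereocentre are formed in one operation, and the ring-fusion relationship and the C3/C19 oxygen pattern are in place before ring B exists.

Enone 7 is simplified by removing the C2 methyl (via iodide 6) and the acetal (via 5) to formyl enone 4, the product of an asymmetric Diels–Alder reaction of diene 1 with methacrolein 2, which sets the single stereocentre from which all others follow. Grignard reagent 11 comes from bromo ketal 10 and but-3-en-2-one 8.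

## Alternatives that were turned down

Alternative 1: The C9–C10 bond of ring B is cut and ring A is taken back to an arene, the phenol A1, whose side chain ends in a dienyl methyl carbonate.
- Forward key step: [Ir(cod)Cl]2 with a chiral phosphoramidite and base would ionise the carbonate to an allyl–iridium complex. The para carbon of the phenolate (C10) would attack the substituted allyl terminus (C9), closing ring B and giving the cross-conjugated dienone A2 with the quaternary C10 and the C9 vinyl group set by the catalyst.
- For it: a cheap aromatic start and one catalytic asymmetric step that makes ring B and two stereocentres. It reaches the bicyclic skeleton in fewer steps than the chosen route, and its absolute control does not depend on an early cycloaddition.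
- Against it: the tether sits meta to the hydroxyl, so the ortho carbon C4 can reach the same allyl terminus through an equally six-membered transition state, and O-allylation competes. The required relative configuration (vinyl anti to the C10 methyl, an axial-type arrangement) is not secured by the catalyst. A2 also contains none of the sp3 centres of ring A: C1=C2 must be reduced, C19 introduced by reductive alkylation across C4=C5, C3 reduced, and the C8 methylidene hydrated with no tether to choose the face, all beside a C9 vinyl group.
- Comparison: the chosen strategy sets C4 and C5 together with C3 and C19 already oxygenated, and relays C9 and C8 through intramolecular events. It is longer to the decalin but leaves no stereocentre to a weakly controlled step.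

Alternative 2: C5–C10 and C3–C4 are cut together, which opens both rings to the acyclic tetraene aldehyde A3 with its single stereocentre at C9.
- Forward key step: Me2AlCl would activate the (E)-2-methyl enal (C4=C5) towards the tethered diene (C10=C1–C2=C3) in an intramolecular Diels–Alder reaction, giving the trans-fused octalin A4.
- For it: it forms two C–C bonds and both rings and sets C4, C5 and C10 at once, which is more than the chosen key step does (two bonds, no ring). Allylic strain at C9 should favour the axial acetic ester arm that this target needs. The C7=C8 alkene and the C9 acetic ester of A4 are ready for the same lactonisation used here.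
- Against it: the diene terminus C10 is fully substituted and carries its methyl on the inside, so the s-cis conformer is disfavoured, and two quaternary centres must form in one cycloaddition. Under a Lewis acid the polyene can also isomerise or cyclise cationically. A4 has no oxygen at C3, which would have to be introduced next to the quaternary C4 from the C1=C2 alkene in several steps. The geometrically defined A3, with a doubly allylic stereocentre, needs a long linear preparation.
- Comparison: the chosen route carries the C3 oxygen from the first step as the enone carbonyl and builds on a ring that already exists.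

Alternative 3: The C8–C9 bond is cut in a fully functionalised ring A, the bromo ketone A5.
- Forward key step: CrCl2 (divalent chromium) would convert the allylic bromide into a trivalent allylchromium species that adds through its γ-carbon C9 to the C8 methyl ketone, closing ring B to give A6 with the tertiary alcohol and the C9 vinyl group formed together.
- For it: it is clearly more step-economical for ring B, since one step replaces the carbonyl coupling, allylic oxidation, rearrangement, lactonisation and reduction used here. It tolerates the C3 acetate, so protecting-group traffic is lighter. It would branch from an intermediate close to 17 of the present route.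
- Against it: a closed, chair-like transition state fused to the forming ring places O-8 and the vinyl group trans-diequatorial, which is the common labdane C9 configuration. This target needs the vinyl group axial and cis to O-8, the arrangement that such a transition state disfavours. The bond also has to form between a ketone and a γ-carbon attached to the quaternary C10.
- Comparison: the chosen route pays five steps for ring B but obtains the axial C9 substituent from a suprafacial shift and C8 from a tether, both of which are predictable. The wanted diastereomer is the intrinsically disfavoured one in Alternative 3, so its shorter sequence carries a risk that sits late and is hard to correct.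

Key step: step 7

Remark on numbering: labdane locants are used for all intermediates; C20 is the C10 methyl, C19 the oxygenated carbon on C4, C18 the C4 methyl, and "syn/anti to C20" gives the face of a substituent. TBDPS = tert-butyldiphenylsilyl, TES = triethylsilyl.

Assumption: the sense of induction in step 1 is set by the choice of TADDOL antipode; the antipode that gives the (R)-aldehyde 4 is used.

## Route

Step 1
Reactants: 1 (E)-3-(tert-butyldimethylsilyloxy)-N,N-dimethylbuta-1,3-dien-1-amine; 2 methacrolein
Product: 4 (R)-1-methyl-4-oxocyclohex-2-ene-1-carbaldehyde, via Diels–Alder cycloadduct 3 (not isolated)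
Conditions: 1-naphthyl-TADDOL (20 mol %), toluene, −78 °C; then 48% aq. HF, MeCN, 0 °C
Reagents that add atoms: none
Why: Hydrogen-bond-catalysed asymmetric Diels–Alder reaction: the TADDOL hydroxyl activates 2 and shields one of its faces, and the amino-bearing diene terminus bonds to the α-carbon, which sets the quaternary centre (later C10) in cycloadduct 3. HF then cleaves the silyl enol ether and β-eliminates dimethylamine, so the C–N stereocentre is erased and only the quaternary centre remains.

Step 2
Reactants: 4 (R)-1-methyl-4-oxocyclohex-2-ene-1-carbaldehyde
Product: 5 (R)-4-(dimethoxymethyl)-4-methylcyclohex-2-en-1-one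
Conditions: HC(OMe)3, CeCl3·7H2O (cat.), MeOH, rt
Reagents that add atoms: trimethyl orthoformate, COC(OC)OC; methanol, CO
Why: Acetalisation; the cerium chloride/orthoformate conditions select the aldehyde over the conjugated ketone. The dimethoxymethyl group is both the masked C9 aldehyde and the bulky substituent that will direct the key step.

Step 3
Reactants: 5 (R)-4-(dimethoxymethyl)-4-methylcyclohex-2-en-1-one
Product: 6 (R)-4-(dimethoxymethyl)-2-iodo-4-methylcyclohex-2-en-1-one
Conditions: I2, pyridine, CH2Cl2, 0 °C → rt
Reagents that add atoms: iodine, II
Why: α-Iodination of the enone by reversible conjugate addition of pyridine, iodination of the resulting enolate and elimination (a Baylis–Hillman-type mechanism); the quaternary centre is not involved and the acetal is stable to the basic medium.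

Step 4
Reactants: 6 (R)-4-(dimethoxymethyl)-2-iodo-4-methylcyclohex-2-en-1-one
Product: 7 (R)-4-(dimethoxymethyl)-2,4-dimethylcyclohex-2-en-1-one
Conditions: MeB(OH)2, Pd(dppf)Cl2 (5 mol %), K2CO3, dioxane/H2O, 80 °C
Reagents that add atoms: methylboronic acid, CB(O)O
Why: Suzuki–Miyaura coupling: zerovalent palladium inserts into the C–I bond, methyl is transferred from boron and reductive elimination gives the 2-methyl enone, whose methyl becomes C18.

Step 5
Reactants: 8 but-3-en-2-one
Product: 10 2-(2-bromoethyl)-2-methyl-1,3-dioxolane, via 4-bromobutan-2-one 9 (not isolated)
Conditions: HBr (g), CH2Cl2, 0 °C; then HOCH2CH2OH, TsOH·H2O (cat.), rt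
Reagents that add atoms: hydrogen bromide, Br; ethylene glycol, OCCO
Why: Conjugate addition of HBr to the enone gives the β-bromo ketone 9, which is ketalised under acid catalysis in the same pot before it can lose HBr again.

Step 6
Reactants: 10 2-(2-bromoethyl)-2-methyl-1,3-dioxolane
Product: 11 [2-(2-methyl-1,3-dioxolan-2-yl)ethyl]magnesium bromide (THF solution, titrated and used at once)
Conditions: Mg, THF, 25–30 °C
Reagents that add atoms: magnesium, [Mg]
Why: Insertion of magnesium into the primary C–Br bond; the ketone is masked and its oxygens are γ to the carbanion, so β-alkoxide elimination is not possible.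

Step 7
Reactants: 7 (R)-4-(dimethoxymethyl)-2,4-dimethylcyclohex-2-en-1-one; 11 [2-(2-methyl-1,3-dioxolan-2-yl)ethyl]magnesium bromide; 12 formaldehyde (monomer, from cracked paraformaldehyde)
Product: 14 (2S,3S,4R)-4-(dimethoxymethyl)-2-(hydroxymethyl)-2,4-dimethyl-3-[2-(2-methyl-1,3-dioxolan-2-yl)ethyl]cyclohexan-1-one, via bromomagnesium enolate 13 (not isolated)
Conditions: 11 (1.6 equiv), CuBr·SMe2 (20 mol %), THF/Me2S, −78 → −40 °C; then CH2O (g), −78 → −30 °C; aq. NH4Cl, −30 °C
Reagents that add atoms: none
Why: CuBr·SMe2 and 11 give a magnesium organocuprate (monovalent copper) that forms a π-complex with enone 7, adds at C5 through a trivalent copper intermediate and reductively eliminates to make C5–C6; this leaves the tetrasubstituted bromomagnesium enolate 13, which adds to monomeric formaldehyde 12 through a closed six-membered aldol transition state to make C4–C19. The closest known reaction type is the copper-catalysed Grignard conjugate addition to 2-methylcyclohex-2-enones with capture of the magnesium enolate by gaseous formaldehyde. No ring is closed: two C–C bonds and two stereocentres are added to the existing ring A. C5 is controlled by the C10 quaternary centre, because in the reactive half-chair the cuprate attacks axially, antiperiplanar to the pseudoaxial dimethoxymethyl group and gauche only to the small methyl, so C6 ends trans to C9. C4 is controlled by C5 and C10, because formaldehyde enters on the enolate face opposite the new vicinal chain (the usual trans outcome of addition–trapping sequences) and opposite the C10 methyl, which would be syn-axial to an electrophile on the other face; the same bias governs alkylation of 4-methyl-3-keto decalin enolates. The step needs 1,4- over 1,2-addition, both facial selectivities and C-hydroxymethylation without retro-aldol; these rest on copper catalysis at low temperature with a primary, unhindered Grignard reagent, on the size difference of the two C10 substituents, and on anhydrous monomeric CH2O at −78 °C with a cold NH4Cl quench (C4 bears no hydrogen, so 14 cannot dehydrate).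

Step 8
Reactants: 14 ring-A hydroxy ketone
Product: 15 ring-A 3,19-diol (C3 hydroxyl syn to C20 and trans to the hydroxymethyl group; acetal and ketal intact)
Conditions: Me4NBH(OAc)3, MeCN/AcOH, −30 → −20 °C
Reagents that add atoms: none
Why: Evans–Saksena reduction: the C19 hydroxyl exchanges onto boron and hydride is delivered intramolecularly to the carbonyl face on the side of C19, so the new hydroxyl is trans to the hydroxymethyl group and syn to C20 (the equatorial alcohol, also the product of axial attack). The weak reductant and the cold anhydrous medium leave the acetal and ketal intact, and reducing C3 now removes a ketone that would compete in step 11.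

Step 9
Reactants: 15 ring-A 3,19-diol
Product: 16 19-O-TBDPS ether of 15 (C3 hydroxyl free)
Conditions: TBDPSCl, imidazole, CH2Cl2, 0 °C → rt
Reagents that add atoms: tert-butyl(chloro)diphenylsilane, CC(C)(C)[Si](Cl)(c1ccccc1)c1ccccc1
Why: Silylation of the primary hydroxyl in preference to the secondary C3 hydroxyl, which is flanked by the quaternary C4. TBDPS is chosen because it withstands aqueous and protic acid, low-valent titanium, hydride and Grignard reagents and can be removed last.

Step 10
Reactants: 16 19-O-TBDPS ether
Product: 17 keto aldehyde (C9 aldehyde on C10; 3-oxobutyl chain C6–C7–C8(=O)–C17 on C5; C3 hydroxyl; 19-OTBDPS)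
Conditions: 1 M HCl (aq.), THF, 0 °C → rt
Reagents that add atoms: water, O
Why: Acid hydrolysis of the dimethyl acetal and of the dioxolane through oxocarbenium ions; the aldehyde cannot enolise and the TBDPS ether is stable. The crude 1,6-keto aldehyde is used at once, before the methyl ketone can aldolise onto C9 to a five-membered ring.

Step 11
Reactants: 17 keto aldehyde
Product: 18 trans-fused bicyclic alkene (C8=C9; C8 methyl; C3 hydroxyl; 19-OTBDPS)
Conditions: TiCl3(DME)1.5, Zn–Cu, DME, reflux, slow addition of 17
Reagents that add atoms: none
Why: Intramolecular McMurry coupling: low-valent titanium joins the C8 ketone and the C9 aldehyde as a titanium pinacolate and deoxygenates it to the C8=C9 alkene, closing the six-membered ring B. The fusion is trans because both arms are equatorial on ring A; the free hydroxyl is carried as its titanium alkoxide.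

Step 12
Reactants: 18 bicyclic alkene
Product: 19 allylic alcohol (C7 hydroxyl axial and anti to C20; C8=C9 retained)
Conditions: SeO2 (0.5 equiv), t-BuOOH, CH2Cl2, 0 °C → rt
Reagents that add atoms: selenium dioxide, O=[Se]=O; tert-butyl hydroperoxide, CC(C)(C)OO
Why: Allylic oxidation by SeO2 (ene reaction followed by a [2,3]-sigmatropic shift): selenium bonds to C9 on the face anti to C20, takes the pseudoaxial H-7 of that face and returns oxygen to C7 on the same face, which gives the axial alcohol. The ring CH2 next to the more substituted alkene carbon (C7) reacts ahead of the C17 methyl.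

Step 13
Reactants: 19 allylic alcohol
Product: 22 C9 acetic acid (C11–C12 on C9; C11 axial and anti to C20; C7=C8; C3 hydroxyl; 19-OTBDPS), via ketene acetal 20 (not isolated), via ethyl ester 21 (not isolated)
Conditions: MeC(OEt)3, EtCO2H (cat.), 140 °C; then LiOH, THF/MeOH/H2O, 40 °C; H3O+
Reagents that add atoms: triethyl orthoacetate, CCOC(C)(OCC)OCC; lithium hydroxide, [Li+].[OH-]
Why: Johnson–Claisen rearrangement: orthoester exchange and loss of ethanol give ketene acetal 20, whose chair-like [3,3] shift transfers C11 suprafacially from the axial C7 oxygen to C9, so C9 becomes a stereocentre with C11 axial and anti to C20 while the alkene moves to C7=C8. Saponification of ester 21 also removes any acetate or orthoester formed reversibly at the C3 hydroxyl.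

Step 14
Reactants: 22 C9 acetic acid
Product: 23 cis-fused 12,8-lactone (O-8 on the face of C11; C8 methyl axial and syn to C20)
Conditions: TfOH (10 mol %), CH2Cl2, 0 °C → rt
Reagents that add atoms: none
Why: Acid-catalysed lactonisation (hydro-acyloxylation of the alkene): protonation at C7 gives the tertiary C8 cation, which the carboxyl group can reach only on the face of its own two-atom tether, so C8–O forms cis to C11 and the C8 methyl becomes axial. The axial C9–C11 bond is aligned with the empty orbital, whereas the equatorial H-9 is poorly placed for a hydride shift.

Step 15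
Reactants: 23 lactone
Product: 24 3,8,12-triol (19-OTBDPS)
Conditions: LiAlH4, THF, 0 °C
Reagents that add atoms: none
Why: Hydride reduction of the lactone to the 8,12-diol; the silyl ether and all stereocentres are untouched.

Step 16
Reactants: 24 triol
Product: 26 3,8-bis(TES) ether with free C12 hydroxyl, via tris(triethylsilyl) ether 25 (not isolated)
Conditions: TESOTf, 2,6-lutidine, CH2Cl2, −78 → 0 °C; then MeOH, PPTS, 0 °C
Reagents that add atoms: triethylsilyl trifluoromethanesulfonate, CC[Si](CC)(CC)OS(=O)(=O)C(F)(F)F
Why: The reactive silyl triflate covers all three hydroxyls, the tertiary O-8 included; mild acid methanolysis then removes only the unhindered primary C12 silyl ether. Masking O-8 prevents closure of the 8,12-ether when C12 is activated.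

Step 17
Reactants: 26 C12 alcohol
Product: 27 C12 iodide (3,8-bis-OTES; 19-OTBDPS)
Conditions: I2, PPh3, imidazole, CH2Cl2, 0 °C → rt
Reagents that add atoms: iodine, II
Why: Appel reaction: the alkoxyphosphonium ion at the primary C12 is displaced by iodide in an SN2 step, and the silylated O-8 cannot intervene.

Step 18
Reactants: 28 chloroprene (2-chlorobuta-1,3-diene)
Product: 29 buta-1,3-dien-2-ylmagnesium chloride (THF solution, used at once)
Conditions: Mg, ZnCl2 (cat.), BrCH2CH2Br (cat.), THF, reflux
Reagents that add atoms: magnesium, [Mg]
Why: Insertion of activated magnesium into the vinylic C–Cl bond, a known way to the 2-butadienyl Grignard reagent.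

Step 19
Reactants: 27 C12 iodide; 29 buta-1,3-dien-2-ylmagnesium chloride
Product: 30 silylated diene (complete carbon skeleton; 3,8-bis-OTES; 19-OTBDPS)
Conditions: Li2CuCl4 (5 mol %), THF, −20 → 0 °C
Reagents that add atoms: none
Why: Copper-catalysed cross-coupling of a Grignard reagent with a primary alkyl iodide: the organocuprate formed in situ displaces iodide at C12 through its sp2 carbon and delivers the 2-substituted diene in one step.

Step 20
Reactants: 30 silylated diene
Product: 31 3,8-diol (19-OTBDPS)
Conditions: HF·pyridine, pyridine, THF, 0 °C
Reagents that add atoms: none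
Why: Buffered fluoride cleaves the two triethylsilyl ethers, while the much more robust neopentyl TBDPS ether stays, so C19 remains masked when C3 is set free.

Step 21
Reactants: 31 3,8-diol
Product: 32 3-acetate (8-hydroxyl free; 19-OTBDPS)
Conditions: Ac2O, pyridine, DMAP (cat.), CH2Cl2, rt
Reagents that add atoms: acetic anhydride, CC(=O)OC(C)=O
Why: DMAP-catalysed acylation; only the secondary C3 hydroxyl reacts, because O-19 is silylated and the tertiary C8 hydroxyl is too hindered at room temperature.

Step 22
Reactants: 32 3-acetate
Product: 33 CNP0313672.1 (3-acetoxy-8,19-dihydroxy labda-13(16),14-diene of the given configuration)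
Conditions: HF·pyridine (excess), pyridine, THF, rt → 40 °C
Reagents that add atoms: none
Why: Fluoride-mediated desilylation under weakly acidic conditions, so no alkoxide forms at C19 and the acetyl group does not migrate from O-3 to O-19; the diene and the tertiary alcohol tolerate diluted HF·pyridine.

## Compound list

1 | (E)-3-(tert-butyldimethylsilyloxy)-N,N-dimethylbuta-1,3-dien-1-amine | CN(C)/C=C/C(=C)O[Si](C)(C)C(C)(C)C | starting material
2 | methacrolein | C=C(C)C=O | starting material
3 | (1R,2S)-4-(tert-butyldimethylsilyloxy)-2-(dimethylamino)-1-methylcyclohex-3-ene-1-carbaldehyde (amino cis to formyl; not isolated) | CN(C)[C@H]1C=C(O[Si](C)(C)C(C)(C)C)CC[C@@]1(C)C=O | intermediate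
4 | (R)-1-methyl-4-oxocyclohex-2-ene-1-carbaldehyde | O=C[C@]1(C)CCC(=O)C=C1 | intermediate
5 | (R)-4-(dimethoxymethyl)-4-methylcyclohex-2-en-1-one | COC(OC)[C@]1(C)CCC(=O)C=C1 | intermediate
6 | (R)-4-(dimethoxymethyl)-2-iodo-4-methylcyclohex-2-en-1-one | COC(OC)[C@]1(C)CCC(=O)C(I)=C1 | intermediate
7 | (R)-4-(dimethoxymethyl)-2,4-dimethylcyclohex-2-en-1-one | COC(OC)[C@]1(C)CCC(=O)C(C)=C1 | intermediate
8 | but-3-en-2-one | C=CC(C)=O | starting material
9 | 4-bromobutan-2-one (not isolated) | CC(=O)CCBr | intermediate
10 | 2-(2-bromoethyl)-2-methyl-1,3-dioxolane | CC1(CCBr)OCCO1 | intermediate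
11 | [2-(2-methyl-1,3-dioxolan-2-yl)ethyl]magnesium bromide | CC1(CC[Mg]Br)OCCO1 | intermediate
12 | formaldehyde (monomer, from paraformaldehyde) | C=O | starting material
13 | bromomagnesium enolate of the conjugate adduct (not isolated) | COC(OC)[C@]2(C)CCC(O[Mg]Br)=C(C)[C@H]2CCC1(C)OCCO1 | intermediate
14 | (2S,3S,4R)-4-(dimethoxymethyl)-2-(hydroxymethyl)-2,4-dimethyl-3-[2-(2-methyl-1,3-dioxolan-2-yl)ethyl]cyclohexan-1-one | COC(OC)[C@]2(C)CCC(=O)[C@](C)(CO)[C@H]2CCC1(C)OCCO1 | intermediate
15 | ring-A 3,19-diol (3-OH syn to C20) | COC(OC)[C@]2(C)CC[C@@H](O)[C@](C)(CO)[C@H]2CCC1(C)OCCO1 | intermediate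
16 | 19-O-TBDPS ether of 15 | COC(OC)[C@]2(C)CC[C@@H](O)[C@](C)(CO[Si](c3ccccc3)(c3ccccc3)C(C)(C)C)[C@H]2CCC1(C)OCCO1 | intermediate
17 | keto aldehyde (C9 aldehyde, C8 methyl ketone) | O=C[C@]2(C)CC[C@@H](O)[C@](C)(CO[Si](c3ccccc3)(c3ccccc3)C(C)(C)C)[C@H]2CCC(C)=O | intermediate
18 | trans-fused bicyclic 8-ene | CC1=C[C@]2(C)CC[C@@H](O)[C@](C)(CO[Si](c3ccccc3)(c3ccccc3)C(C)(C)C)[C@H]2CC1 | intermediate
19 | 8-en-7-ol, 7-OH axial and anti to C20 | CC1=C[C@]2(C)CC[C@@H](O)[C@](C)(CO[Si](c3ccccc3)(c3ccccc3)C(C)(C)C)[C@H]2C[C@@H]1O | intermediate
20 | mixed ketene acetal at O-7 (not isolated) | CC1=C[C@]2(C)CC[C@@H](O)[C@](C)(CO[Si](c3ccccc3)(c3ccccc3)C(C)(C)C)[C@H]2C[C@@H]1OC(=C)OCC | intermediate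
21 | ethyl ester of 22 (not isolated) | CCOC(=O)C[C@@H]1[C@]2(C)CC[C@@H](O)[C@](C)(CO[Si](c3ccccc3)(c3ccccc3)C(C)(C)C)[C@H]2CC=C1C | intermediate
22 | 7-en-12-oic acid (C11 axial on C9) | OC(=O)C[C@@H]1[C@]2(C)CC[C@@H](O)[C@](C)(CO[Si](c3ccccc3)(c3ccccc3)C(C)(C)C)[C@H]2CC=C1C | intermediate
23 | cis-fused 12,8-lactone | O=C4C[C@@H]1[C@]2(C)CC[C@@H](O)[C@](C)(CO[Si](c3ccccc3)(c3ccccc3)C(C)(C)C)[C@H]2CC[C@]1(C)O4 | intermediate
24 | 3,8,12-triol, 19-OTBDPS | OCC[C@@H]1[C@]2(C)CC[C@@H](O)[C@](C)(CO[Si](c3ccccc3)(c3ccccc3)C(C)(C)C)[C@H]2CC[C@]1(C)O | intermediate
25 | 3,8,12-tris(TES) ether (not isolated) | CC[Si](CC)(CC)OCC[C@@H]1[C@]2(C)CC[C@@H](O[Si](CC)(CC)CC)[C@](C)(CO[Si](c3ccccc3)(c3ccccc3)C(C)(C)C)[C@H]2CC[C@]1(C)O[Si](CC)(CC)CC | intermediate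
26 | 3,8-bis(TES) ether, 12-ol | OCC[C@@H]1[C@]2(C)CC[C@@H](O[Si](CC)(CC)CC)[C@](C)(CO[Si](c3ccccc3)(c3ccccc3)C(C)(C)C)[C@H]2CC[C@]1(C)O[Si](CC)(CC)CC | intermediate
27 | 12-iodide | ICC[C@@H]1[C@]2(C)CC[C@@H](O[Si](CC)(CC)CC)[C@](C)(CO[Si](c3ccccc3)(c3ccccc3)C(C)(C)C)[C@H]2CC[C@]1(C)O[Si](CC)(CC)CC | intermediate
28 | chloroprene | C=CC(Cl)=C | starting material
29 | buta-1,3-dien-2-ylmagnesium chloride | C=CC(=C)[Mg]Cl | intermediate
30 | 3,8-bis(TES), 19-TBDPS protected target skeleton | C=CC(=C)CC[C@@H]1[C@]2(C)CC[C@@H](O[Si](CC)(CC)CC)[C@](C)(CO[Si](c3ccccc3)(c3ccccc3)C(C)(C)C)[C@H]2CC[C@]1(C)O[Si](CC)(CC)CC | intermediate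
31 | 3,8-diol, 19-OTBDPS | C=CC(=C)CC[C@@H]1[C@]2(C)CC[C@@H](O)[C@](C)(CO[Si](c3ccccc3)(c3ccccc3)C(C)(C)C)[C@H]2CC[C@]1(C)O | intermediate
32 | 3-acetate, 19-OTBDPS | C=CC(=C)CC[C@@H]1[C@]2(C)CC[C@@H](OC(C)=O)[C@](C)(CO[Si](c3ccccc3)(c3ccccc3)C(C)(C)C)[C@H]2CC[C@]1(C)O | intermediate
33 | CNP0313672.1 | C=CC(=C)CC[C@@H]1[C@]2(C)CC[C@@H](OC(C)=O)[C@](C)(CO)[C@H]2CC[C@]1(C)O | target

## Step count and least certain steps

Total step count: 22. Longest linear sequence: 19 steps (steps 1–4, 7–17 and 19–22); steps 5–6 and 18 prepare the two Grignard reagents.

Step 7 (key step). What may go wrong: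
- insufficient facial discrimination at C5 between the methyl and the dimethoxymethyl group, possibly eroded by coordination of the acetal oxygens to magnesium;
- slow addition to the α-methyl, γ-quaternary enone, which lets 1,2-addition compete;
- incomplete or reversible capture of the hindered tetrasubstituted enolate by formaldehyde (protonation, hemiformal formation).

Fallback: set out from 7 and 11 and run the copper-catalysed addition at −78 °C with Me3SiCl present, which accelerates the 1,4-addition and gives the trimethylsilyl enol ether F1 as an isolable compound. The lithium enolate is then regenerated from F1 with MeLi in THF and hydroxymethylated with 12 at −78 °C, which comes back to 14. The two bond formations are separated and each can be optimised alone.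

Step 11. What may go wrong: the coupling may stop at the pinacol stage, the 1,6-keto aldehyde may aldolise on the Lewis-acidic titanium surface before it couples, or intermolecular coupling may compete. Fallback: from 17, excess Ph3P=CH2 converts both carbonyl groups into alkenes to give the diene F2, and ring-closing metathesis with the second-generation Hoveyda–Grubbs catalyst closes ring B with loss of ethene, returning to 18.

Step 12. What may go wrong: competing oxidation of the C17 methyl group, over-oxidation of the allylic alcohol to the enone, or incomplete facial control. Fallback: from 18, CrO3·3,5-dimethylpyrazole oxidises C7 (and the C3 carbinol) to the ene-dione F3. NaBH4/CeCl3·7H2O reduces both carbonyls by axial attack to the diequatorial diol F4. A Mitsunobu reaction with AcOH inverts only the allylic C7 centre (the neopentyl-type C3 carbinol cannot be displaced) to the axial acetate F5, and K2CO3/MeOH returns to 19.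

Step 14. What may go wrong: the C8 cation may lose a proton to isomeric alkenes or rearrange before it is trapped, and the strong acid may attack the silyl ether. Fallback: from 22, iodolactonisation (I2, NaHCO3, MeCN) gives the iodolactone F6 by anti addition under neutral conditions (O-8 on the face of C11, iodine at C7), and Bu3SnH/AIBN removes the iodine, returning to 23.

Step 19. What may go wrong: the butadienyl Grignard reagent may react through its allenyl form or dimerise, and the iodide may undergo reduction or homocoupling instead of cross-coupling. Fallback: from 27, displacement with lithium acetylide–ethylenediamine in DMSO gives the terminal alkyne F7, and enyne cross-metathesis with ethene and the second-generation Grubbs catalyst converts it into the 2-substituted diene, returning to 30.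

## Further compounds

F1 | step 7 | trimethylsilyl enol ether of the conjugate adduct | COC(OC)[C@]2(C)CCC(O[Si](C)(C)C)=C(C)[C@H]2CCC1(C)OCCO1
F2 | step 11 | diene from double methylenation of 17 (C9 vinyl on C10, 3-methylbut-3-enyl on C5) | C=C[C@]2(C)CC[C@@H](O)[C@](C)(CO[Si](c3ccccc3)(c3ccccc3)C(C)(C)C)[C@H]2CCC(C)=C
F3 | step 12 | bicyclic 8-ene-3,7-dione | CC1=C[C@]2(C)CCC(=O)[C@](C)(CO[Si](c3ccccc3)(c3ccccc3)C(C)(C)C)[C@H]2CC1=O
F4 | step 12 | 8-ene-3,7-diol, both hydroxyls equatorial and syn to C20 | CC1=C[C@]2(C)CC[C@@H](O)[C@](C)(CO[Si](c3ccccc3)(c3ccccc3)C(C)(C)C)[C@H]2C[C@H]1O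
F5 | step 12 | 7-acetate with acetoxy axial and anti to C20, 3-OH free | CC1=C[C@]2(C)CC[C@@H](O)[C@](C)(CO[Si](c3ccccc3)(c3ccccc3)C(C)(C)C)[C@H]2C[C@@H]1OC(C)=O
F6 | step 14 | 7-iodo 12,8-lactone (iodine syn to C20) | O=C4C[C@@H]1[C@]2(C)CC[C@@H](O)[C@](C)(CO[Si](c3ccccc3)(c3ccccc3)C(C)(C)C)[C@H]2C[C@@H](I)[C@]1(C)O4
F7 | step 19 | terminal alkyne (but-3-ynyl chain on C9) | C#CCC[C@@H]1[C@]2(C)CC[C@@H](O[Si](CC)(CC)CC)[C@](C)(CO[Si](c3ccccc3)(c3ccccc3)C(C)(C)C)[C@H]2CC[C@]1(C)O[Si](CC)(CC)CC
A1 | alternative 1 | 3-[(4E)-6-(methoxycarbonyloxy)-3-methylidenehex-4-en-1-yl]-2,4-dimethylphenol | Cc1ccc(O)c(C)c1CCC(=C)/C=C/COC(=O)OC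
A2 | alternative 1 | bicyclic cross-conjugated dienone with C10 methyl, C9 vinyl and C8 methylidene | C=C[C@@H]1[C@]2(C)C=CC(=O)C(C)=C2CCC1=C
A3 | alternative 2 | methyl (4Z,7E)-4,8-dimethyl-9-oxo-3-[(2E)-penta-2,4-dien-2-yl]nona-4,7-dienoate | C=C/C=C(\C)[C@@H](CC(=O)OC)/C(C)=C\C/C=C(\C)C=O
A4 | alternative 2 | trans-fused octalin with C4 formyl and methyl, C10 methyl, C9 methoxycarbonylmethyl, C1=C2 and C7=C8 | COC(=O)C[C@@H]1[C@]2(C)C=CC[C@](C)(C=O)[C@H]2CC=C1C
A5 | alternative 3 | ring-A bromo ketone with 3-acetoxy, 19-O-tert-butyldimethylsilyl, C10 (E)-3-bromoprop-1-enyl and C5 3-oxobutyl | BrC/C=C/[C@]2(C)CC[C@@H](OC(C)=O)[C@](C)(CO[Si](C)(C)C(C)(C)C)[C@H]2CCC(C)=O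
A6 | alternative 3 | 9-vinyl-8-hydroxy trans-decalin, 3-acetoxy, 19-O-tert-butyldimethylsilyl | C=C[C@@H]1[C@]2(C)CC[C@@H](OC(C)=O)[C@](C)(CO[Si](C)(C)C(C)(C)C)[C@H]2CC[C@]1(C)O
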